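**Plan**
- Cuts, in order: the O6–acyl bond (epoxyangelate); the C4–O bond (angelate, to be formed with inversion); the isopropyl group read as isopropenyl; ring bond C4–C5; finally the bond between furan C2 and its carbinol carbon.
- Enabling feature: in the cyclohexenone ring, carbinol carbon C4 is bonded to C5, which carries the three-carbon branch. This is the retron of a carbonyl-ene closure. In addition, C1(=O)–C2=C3–C4(–O) is a cis-2-ene-1,4-dioxygenated four-carbon unit, which corresponds to the four carbons of an oxidatively opened furan ring.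
- Forward, main line: 3-furanmethanol → TIPS ether → asymmetric furyl transfer to 3-methylbut-2-enal → TES ether → singlet-oxygen dearomatisation to a (Z)-4-oxo-2-enal → ene closure of the only carbocycle → hydrogenation → Mitsunobu angeloylation → TES removal → epoxyangeloylation → TIPS removal.
- Side branch: angelic acid → (Z)-allylic alcohol → Sharpless epoxidation (forms the oxirane ring) → epoxy acid. Angelic acid also supplies the C4 acyl group.
- Stereochemistry: C6 comes from the chiral amino-alcohol catalyst. C5 and C4 are relayed from C6 in the ene step, and C4 is then inverted in the Mitsunobu step. The oxirane centres come from L-(+)-DET. The acyl Z geometry comes from angelic acid, and the ring Z alkene comes from the furan.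

Key step: step 8

Remark on the chemistry: ring atoms are numbered C1 (C=O), C2 (C–CH2O), C3 (=CH), C4 (CH–O-angeloyl), C5 (CH–isopropyl) and C6 (CH–O-epoxyangeloyl). The same labels are used for the corresponding atoms of the furan and open-chain precursors. (+)-MIB, (2R)-3-exo-morpholinoisoborneol, is taken as a purchasable ligand.

**Step 1**
Reactants: 1 angelic acid, (2Z)-2-methylbut-2-enoic acid
Product: 2 (2Z)-2-methylbut-2-en-1-ol
Conditions: LiAlH4, Et2O, 0 °C → rt; then H2O
Reagents that add atoms: none
Why: Hydride reduction of the carboxylic acid to the primary allylic alcohol should leave the trisubstituted Z alkene unchanged, since no addition–elimination path for Z/E exchange is open.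

**Step 2**
Reactants: 2 (2Z)-2-methylbut-2-en-1-ol
Product: 3 [(2S,3R)-2,3-dimethyloxiran-2-yl]methanol
Conditions: Ti(OiPr)4 (10 mol %), L-(+)-DET (12 mol %), t-BuOOH, 4 Å MS, CH2Cl2, −20 °C; non-aqueous work-up
Reagents that add atoms: tert-butyl hydroperoxide, CC(C)(C)OO
Why: In this Sharpless asymmetric epoxidation, L-(+)-DET follows the usual enantiofacial rule and should give the (2S) epoxy alcohol, while syn addition to the Z alkene fixes C3 as R (methyl cis to CH2OH).

**Step 3**
Reactants: 3 [(2S,3R)-2,3-dimethyloxiran-2-yl]methanol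
Product: 4 (2R,3R)-2,3-dimethyloxirane-2-carboxylic acid (epoxyangelic acid)
Conditions: TEMPO (cat.), PhI(OAc)2, MeCN/H2O, 0 °C → rt
Reagents that add atoms: water, O
Why: Oxoammonium oxidation of the primary alcohol through the aldehyde hydrate is close to neutral, so the oxirane and both non-enolisable centres are kept, and the C2 descriptor changes from S to R only because the substituent ranking changes.

**Step 4**
Reactants: 5 furan-3-ylmethanol
Product: 6 (furan-3-ylmethoxy)tri(propan-2-yl)silane
Conditions: TIPSCl, imidazole, DMF, rt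
Reagents that add atoms: chlorotri(propan-2-yl)silane, CC(C)[Si](Cl)(C(C)C)C(C)C
Why: This is a standard silylation, and TIPS is chosen because it should withstand n-BuLi, Me2AlCl and the later TES cleavage and is the silyl group least prone to migrate from O to C.

**Step 5**
Reactants: 6 (furan-3-ylmethoxy)tri(propan-2-yl)silane; 7 3-methylbut-2-enal
Product: 10 (1S)-3-methyl-1-[3-({[tri(propan-2-yl)silyl]oxy}methyl)furan-2-yl]but-2-en-1-ol, via 2-lithiofuran 8 (not isolated), via ethyl(furyl)zinc 9 (not isolated)
Conditions: n-BuLi, Et2O, −78 → 0 °C (no HMPA); EtZnCl (from Et2Zn + ZnCl2), −78 → 0 °C; TEEDA (N,N,N',N'-tetraethylethylenediamine), (+)-MIB (10 mol %), toluene; 7, 0 °C; aq NH4Cl; Et3N-deactivated silica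
Reagents that add atoms: none
Why: C2-lithiation directed by the CH2O group, transmetalation to the mixed ethyl(heteroaryl)zinc and amino-alcohol-catalysed asymmetric 1,2-addition to the enal should set the (S) carbinol centre (future C6), because (+)-MIB directs furyl transfer to the Re face of 7 while TEEDA masks LiCl and suppresses the racemic background.

**Step 6**
Reactants: 10 (S)-furyl carbinol
Product: 11 triethyl{[(1S)-3-methyl-1-[3-({[tri(propan-2-yl)silyl]oxy}methyl)furan-2-yl]but-2-en-1-yl]oxy}silane
Conditions: TESCl, imidazole, CH2Cl2, 0 °C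
Reagents that add atoms: chlorotriethylsilane, CC[Si](Cl)(CC)CC
Why: Basic silylation avoids ionisation of the acid-labile furyl allyl carbinol, blocks the pyranone-forming (Achmatowicz) path in step 7, and gives a group removable in the presence of TIPS without touching the stereocentre.

**Step 7**
Reactants: 11 TES/TIPS-protected furan
Product: 13 (2Z,5S)-7-methyl-4-oxo-5-[(triethylsilyl)oxy]-3-({[tri(propan-2-yl)silyl]oxy}methyl)octa-2,6-dienal, via furan endoperoxide 12 (not isolated)
Conditions: O2, tetraphenylporphyrin (cat.), visible light, CH2Cl2, −78 °C; Me2S, −78 °C → rt; short neutral filtration, used at once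
Reagents that add atoms: dioxygen, O=O
Why: [4+2] cycloaddition of singlet oxygen across furan C2/C5 is much faster than its ene reaction with the trisubstituted alkene, and Me2S reduction of the O–O bond then opens the ring to the cis-enedicarbonyl, so the furan ring geometry becomes the Z C2=C3 bond and no stereocentre is touched.

**Step 8**
Reactants: 13 (Z)-4-oxo-2-enal
Product: 14 (4S,5R,6S)-4-hydroxy-5-(prop-1-en-2-yl)-6-[(triethylsilyl)oxy]-2-({[tri(propan-2-yl)silyl]oxy}methyl)cyclohex-2-en-1-one
Conditions: Me2AlCl (1.5 equiv), CH2Cl2 (dilute), −78 → −40 °C; aq NaHCO3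
Reagents that add atoms: none
Why: Me2AlCl binds the aldehyde oxygen, the trisubstituted alkene attacks the aldehyde carbon C4 through its less substituted end C5, and a methyl hydrogen passes to oxygen; this is a type 1 intramolecular carbonyl-ene reaction whose closest relatives are the closures of citronellal to isopulegol and of neral to isopiperitenol. The only ring formed is the six-membered carbocycle, closed 6-exo-trig at both partners (the carbonyl oxygen and the C(CH3)2 terminus stay outside the ring), and closure is possible only because the furan-derived C2=C3 bond holds C1 and C4 cis. C5 is set by C6, because allylic 1,3-strain with the cis methyl places H6 in the alkene plane, so the tether reaches only one alkene face and OTES and isopropenyl end up trans-diequatorial. C4 is set by the chair-like transition state, in which the aluminium-bound oxygen takes the equatorial site anti to the C5–C6 bond and gives the 4,5-trans alcohol. The required chemoselectivity for the aldehyde follows from ring size, since attack at C1, C2 or C3 would give a three-membered, four-membered or 5-endo five-membered ring, and Me2AlCl scavenges protons (with loss of methane), which protects the TES ether, the new 1,1-disubstituted alkene and the epimerisable C6. The 4,5-trans outcome is the one wanted, because step 10 introduces the angelate with inversion.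

**Step 9**
Reactants: 14 ene product
Product: 15 (4S,5R,6S)-4-hydroxy-5-(propan-2-yl)-6-[(triethylsilyl)oxy]-2-({[tri(propan-2-yl)silyl]oxy}methyl)cyclohex-2-en-1-one
Conditions: H2 (1 atm), RhCl(PPh3)3 (5 mol %), toluene, rt
Reagents that add atoms: none
Why: Homogeneous hydrogenation discriminates by substitution, so the 1,1-disubstituted isopropenyl group is reduced and the trisubstituted conjugated enone is not (as in carvone to carvotanacetone), and no stereocentre is formed.

**Step 10**
Reactants: 15 4,5-trans alcohol; 1 angelic acid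
Product: 16 (4R,5R,6S)-4-{[(2Z)-2-methylbut-2-enoyl]oxy}-5-(propan-2-yl)-6-[(triethylsilyl)oxy]-2-({[tri(propan-2-yl)silyl]oxy}methyl)cyclohex-2-en-1-one
Conditions: PPh3, DIAD, toluene, 0 °C → rt
Reagents that add atoms: none
Why: In this Mitsunobu esterification the allylic C4 alkoxyphosphonium ion is displaced by angelate in an SN2 sense, which inverts C4 to R (cis to isopropyl), and because the acid acts only as a carboxylate nucleophile its carbonyl is never activated and Z to E drift to the tiglate is avoided.

**Step 11**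
Reactants: 16 C4 angelate
Product: 17 (4R,5S,6S)-6-hydroxy-4-{[(2Z)-2-methylbut-2-enoyl]oxy}-5-(propan-2-yl)-2-({[tri(propan-2-yl)silyl]oxy}methyl)cyclohex-2-en-1-one
Conditions: HF·pyridine, pyridine, THF, 0 °C
Reagents that add atoms: none
Why: Buffered fluoride desilylation cleaves TES far faster than TIPS and spares the angelate and the enone, and the C5 descriptor changes only through substituent ranking.

**Step 12**
Reactants: 17 C6 alcohol; 4 (2R,3R)-epoxyangelic acid
Product: 18 (4R,5R,6S)-6-{[(2R,3R)-2,3-dimethyloxirane-2-carbonyl]oxy}-4-{[(2Z)-2-methylbut-2-enoyl]oxy}-5-(propan-2-yl)-2-({[tri(propan-2-yl)silyl]oxy}methyl)cyclohex-2-en-1-one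
Conditions: DCC, DMAP (cat.), CH2Cl2, 0 °C → rt
Reagents that add atoms: none
Why: In this Steglich esterification acid 4 has no alpha hydrogen and cannot racemise, the C6–O bond is not broken, the equatorial C6 ester is also the more stable epimer, and any minor enantiomer of either partner ends up as a separable diastereomer.

**Step 13**
Reactants: 18 TIPS ether
Product: 19 target, (4R,5R,6S)-6-{[(2R,3R)-2,3-dimethyloxirane-2-carbonyl]oxy}-2-(hydroxymethyl)-4-{[(2Z)-2-methylbut-2-enoyl]oxy}-5-(propan-2-yl)cyclohex-2-en-1-one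
Conditions: Et3N·3HF, MeCN, rt
Reagents that add atoms: none
Why: Nearly neutral fluoride cleavage of the primary allylic silyl ether should be mild enough for the oxirane ester, the angelate and the base-sensitive acyloxy enone.

**Compound list**
1 | angelic acid, (2Z)-2-methylbut-2-enoic acid | C/C=C(/C)C(=O)O | starting material
2 | (2Z)-2-methylbut-2-en-1-ol | C/C=C(/C)CO | intermediate
3 | [(2S,3R)-2,3-dimethyloxiran-2-yl]methanol | OC[C@]1(C)O[C@@H]1C | intermediate
4 | (2R,3R)-2,3-dimethyloxirane-2-carboxylic acid | OC(=O)[C@]1(C)O[C@@H]1C | intermediate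
5 | furan-3-ylmethanol | OCc1ccoc1 | starting material
6 | (furan-3-ylmethoxy)tri(propan-2-yl)silane | CC(C)[Si](OCc1ccoc1)(C(C)C)C(C)C | intermediate
7 | 3-methylbut-2-enal | CC(C)=CC=O | starting material
8 | [3-({[tri(propan-2-yl)silyl]oxy}methyl)furan-2-yl]lithium | [Li]c1occc1CO[Si](C(C)C)(C(C)C)C(C)C | intermediate
9 | ethyl[3-({[tri(propan-2-yl)silyl]oxy}methyl)furan-2-yl]zinc | CC[Zn]c1occc1CO[Si](C(C)C)(C(C)C)C(C)C | intermediate
10 | (1S)-3-methyl-1-[3-({[tri(propan-2-yl)silyl]oxy}methyl)furan-2-yl]but-2-en-1-ol | CC(C)[Si](OCc1ccoc1[C@@H](O)C=C(C)C)(C(C)C)C(C)C | intermediate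
11 | TES ether of 10, (1S) | CC(C)[Si](OCc1ccoc1[C@@H](O[Si](CC)(CC)CC)C=C(C)C)(C(C)C)C(C)C | intermediate
12 | 2,3,7-trioxabicyclo[2.2.1]hept-5-ene endoperoxide of 11 (O2 across furan C2/C5, bridgeheads unassigned) | CC(C)[Si](OCC1=CC2OOC1([C@@H](O[Si](CC)(CC)CC)C=C(C)C)O2)(C(C)C)C(C)C | intermediate
13 | (2Z,5S)-7-methyl-4-oxo-5-[(triethylsilyl)oxy]-3-({[tri(propan-2-yl)silyl]oxy}methyl)octa-2,6-dienal | O=C/C=C(\C(=O)[C@@H](O[Si](CC)(CC)CC)C=C(C)C)CO[Si](C(C)C)(C(C)C)C(C)C | intermediate
14 | (4S,5R,6S)-4-hydroxy-5-(prop-1-en-2-yl)-6-[(triethylsilyl)oxy]-2-({[tri(propan-2-yl)silyl]oxy}methyl)cyclohex-2-en-1-one | O[C@H]1C=C(CO[Si](C(C)C)(C(C)C)C(C)C)C(=O)[C@@H](O[Si](CC)(CC)CC)[C@@H]1C(C)=C | intermediate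
15 | (4S,5R,6S)-4-hydroxy-5-(propan-2-yl)-6-[(triethylsilyl)oxy]-2-({[tri(propan-2-yl)silyl]oxy}methyl)cyclohex-2-en-1-one | O[C@H]1C=C(CO[Si](C(C)C)(C(C)C)C(C)C)C(=O)[C@@H](O[Si](CC)(CC)CC)[C@@H]1C(C)C | intermediate
16 | (4R,5R,6S)-4-angeloyloxy-5-(propan-2-yl)-6-[(triethylsilyl)oxy]-2-({[tri(propan-2-yl)silyl]oxy}methyl)cyclohex-2-en-1-one | C/C=C(/C)C(=O)O[C@@H]1C=C(CO[Si](C(C)C)(C(C)C)C(C)C)C(=O)[C@@H](O[Si](CC)(CC)CC)[C@@H]1C(C)C | intermediate
17 | (4R,5S,6S)-4-angeloyloxy-6-hydroxy-5-(propan-2-yl)-2-({[tri(propan-2-yl)silyl]oxy}methyl)cyclohex-2-en-1-one | C/C=C(/C)C(=O)O[C@@H]1C=C(CO[Si](C(C)C)(C(C)C)C(C)C)C(=O)[C@@H](O)[C@@H]1C(C)C | intermediate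
18 | (4R,5R,6S)-4-angeloyloxy-6-{[(2R,3R)-2,3-dimethyloxirane-2-carbonyl]oxy}-5-(propan-2-yl)-2-({[tri(propan-2-yl)silyl]oxy}methyl)cyclohex-2-en-1-one | C/C=C(/C)C(=O)O[C@@H]1C=C(CO[Si](C(C)C)(C(C)C)C(C)C)C(=O)[C@@H](OC(=O)[C@]2(C)O[C@@H]2C)[C@@H]1C(C)C | intermediate
19 | CNP0293054.1, (4R,5R,6S)-4-angeloyloxy-6-{[(2R,3R)-2,3-dimethyloxirane-2-carbonyl]oxy}-2-(hydroxymethyl)-5-(propan-2-yl)cyclohex-2-en-1-one | C/C=C(/C)C(=O)O[C@@H]1C=C(CO)C(=O)[C@@H](OC(=O)[C@]2(C)O[C@@H]2C)[C@@H]1C(C)C | target

Total step count: 13. Longest linear sequence: 10 (steps 4–13, from furan-3-ylmethanol).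

**Steps most likely to fail**

Step 8. The enal may isomerise from Z to E before closure. Bond formation may also turn stepwise, so that the tertiary cation is lost to chloride capture or to unselective proton loss instead of the ordered hydrogen transfer. C6 may epimerise by enolisation of the beta,gamma-unsaturated ketone. The fallback sets out from 13 and returns at 15. Compound 13 is treated with SnCl4 in CH2Cl2 at −78 °C, so that C–C bond formation is deliberately ended by chloride capture (chloro-Prins cyclisation). This should give (4S,5R,6S)-5-(2-chloropropan-2-yl)-4-hydroxy-6-[(triethylsilyl)oxy]-2-({[tri(propan-2-yl)silyl]oxy}methyl)cyclohex-2-en-1-one F1. Radical dechlorination (Bu3SnH, AIBN, toluene, 80 °C) then leads directly to 15 and makes step 9 unnecessary.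

Step 10. Displacement next to the isopropyl-bearing carbon may be slow for an acid of only moderate acidity. Acyl transfer with retention, elimination towards a dienone followed by aromatisation, or plain recovery of the alcohol could then compete. The fallback sets out from 15 and returns at 16, and it separates the inversion from the angeloylation. A Mitsunobu reaction with the more acidic 4-nitrobenzoic acid (PPh3, DIAD, THF) should give (4R,5R,6S)-4-[(4-nitrobenzoyl)oxy]-5-(propan-2-yl)-6-[(triethylsilyl)oxy]-2-({[tri(propan-2-yl)silyl]oxy}methyl)cyclohex-2-en-1-one F2. Brief methanolysis (K2CO3, MeOH, 0 °C) gives the 4,5-cis alcohol (4R,5R,6S)-4-hydroxy-5-(propan-2-yl)-6-[(triethylsilyl)oxy]-2-({[tri(propan-2-yl)silyl]oxy}methyl)cyclohex-2-en-1-one F3. This alcohol is acylated with retention by the preformed mixed anhydride (2Z)-2-methylbut-2-enoic 2,4,6-trichlorobenzoic anhydride F4 (made from 1, 2,4,6-trichlorobenzoyl chloride and Et3N) in toluene at 80 °C without DMAP (Yamaguchi-type esterification), which gives 16.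

Step 5. The silyl group may migrate from oxygen to C2 in the lithiofuran, ethyl transfer may compete with furyl transfer, and lithium salts may promote a racemic background addition that erodes the enantiomeric purity. The fallback sets out from 6 and returns at 10, and it reverses the polarity of the union. The lithiated furan is quenched with DMF to give 3-({[tri(propan-2-yl)silyl]oxy}methyl)furan-2-carbaldehyde F5. Separately, 1-bromo-2-methylprop-1-ene and t-BuLi (Et2O, −78 °C) give (2-methylprop-1-enyl)lithium F6, which EtZnCl converts into ethyl(2-methylprop-1-enyl)zinc F7. Alkenyl transfer from this reagent to the Si face of the heteroaromatic aldehyde, catalysed by (−)-MIB in the presence of TEEDA (toluene, 0 °C), should give the same (S) carbinol 10.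

**Further compounds**
F1 | step 8 | (4S,5R,6S)-5-(2-chloropropan-2-yl)-4-hydroxy-6-[(triethylsilyl)oxy]-2-({[tri(propan-2-yl)silyl]oxy}methyl)cyclohex-2-en-1-one | O[C@H]1C=C(CO[Si](C(C)C)(C(C)C)C(C)C)C(=O)[C@@H](O[Si](CC)(CC)CC)[C@@H]1C(C)(C)Cl
F2 | step 10 | (4R,5R,6S)-4-[(4-nitrobenzoyl)oxy]-5-(propan-2-yl)-6-[(triethylsilyl)oxy]-2-({[tri(propan-2-yl)silyl]oxy}methyl)cyclohex-2-en-1-one | O=C(O[C@@H]1C=C(CO[Si](C(C)C)(C(C)C)C(C)C)C(=O)[C@@H](O[Si](CC)(CC)CC)[C@@H]1C(C)C)c1ccc(cc1)[N+](=O)[O-]
F3 | step 10 | (4R,5R,6S)-4-hydroxy-5-(propan-2-yl)-6-[(triethylsilyl)oxy]-2-({[tri(propan-2-yl)silyl]oxy}methyl)cyclohex-2-en-1-one | O[C@@H]1C=C(CO[Si](C(C)C)(C(C)C)C(C)C)C(=O)[C@@H](O[Si](CC)(CC)CC)[C@@H]1C(C)C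
F4 | step 10 | (2Z)-2-methylbut-2-enoic 2,4,6-trichlorobenzoic anhydride | C/C=C(/C)C(=O)OC(=O)c1c(Cl)cc(Cl)cc1Cl
F5 | step 5 | 3-({[tri(propan-2-yl)silyl]oxy}methyl)furan-2-carbaldehyde | O=Cc1occc1CO[Si](C(C)C)(C(C)C)C(C)C
F6 | step 5 | (2-methylprop-1-enyl)lithium | [Li]C=C(C)C
F7 | step 5 | ethyl(2-methylprop-1-enyl)zinc | CC[Zn]C=C(C)C
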